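## The problem

The target 15 is a 2,3-disubstituted 2,3-dihydro-1-benzofuran. A benzene ring (ring A) is fused to an oxygen heterocycle (ring B) that carries a 3-oxoprop-1-en-2-yl group on C2 and a tiglate on C3, and a 1-(tigloyloxy)ethyl group sits on C5, para to the ring oxygen O1. C2 (R) and C3 (S) are neighbours and trans, so they can be set together or one from the other. The (R)-carbinol carbon of the side chain lies across ring A, out of their reach, and needs reagent control. Both esters sit on benzylic carbons: the C3 ester can leave together with the C2 hydrogen to give the aromatic benzofuran, and the side-chain ester, para to O1, ionises easily. The α-substituted acrolein is a Michael acceptor and will not survive organolithium, hydride or phosphine reagents, so it has to appear last. The two identical acyl groups must go on with opposite stereochemical courses if the ring is first made cis. The feature that invites a short route is the C2–C3 bond: HO–C3–C2–C(=CH2) is a homoallylic alcohol whose carbinol carbon is benzylic, the product pattern of a [2,3]-Wittig rearrangement. Because C2 is also bonded to O1, the rearrangement substrate is an eight-membered benzo-fused cyclic diether and the shift is transannular.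

## Retrosynthesis

**15 to 13.** The aldehyde C=O is removed first, which leads back through allylic alcohol 14 to the propen-2-yl compound 13. An enal carried earlier would be reduced in the transfer hydrogenation and attacked in the Mitsunobu and lithiation steps. A protected CH2OH carried from the start would add a second allylic leaving group to the rearrangement substrate and cost two more steps. Forward, SeO2 has to prefer the electron-rich 1,1-disubstituted alkene over the two electron-poor tiglate alkenes, and the methyl group over the C2 methine.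

**13 to 10.** The side-chain ester C–O bond is cut (13 to alcohol 12 and tiglic acid 9), then the carbinol C–H bond (12 to ketone 11), then the ketone is masked (11 to ketal 10). The remote stereocenter is best set by a catalyst that ignores the ring, and the electron-rich 1-arylethanol is acylated with retention because a Mitsunobu reaction there would risk ionisation. The ketal is needed because the key step uses t-BuLi; it is the only protecting group of the route.

**10 to 8.** The C3–O ester bond is cut with inversion, giving the cis alcohol 8 and 9. A retentive acylation would require the trans alcohol, which the key step cannot deliver. An oxidation–reduction detour through the C3 ketone would place C2 next to a carbonyl group and lose it. Forward, the Mitsunobu substitution has to outrun elimination to the benzofuran.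

**8 to 6.** The C2–C3 bond is cut and the C3 oxygen is reconnected to the terminal methylene carbon, which gives the eight-membered enol ether 6 by way of the benzylic organolithium 7. Cuts at O1–C2 or C7a–O1 lead to open-chain epoxides or diols whose two stereocenters must be built separately. This cut sets both at once and ties their relationship to ring geometry. Compound 6 has no stereocenter, and the forward reaction must lithiate one of two enantiotopic benzylic hydrogens.

**6 to 1 and 2.** The enol ether double bond is moved back to the exocyclic position (6 to 5), the O5–C4 ether bond is cut (5 to chloro alcohol 4), the ketal is removed (4 to 3) and the O1–C2 ether bond is cut (3 to phenol 1 and dichloride 2).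
- The ring is closed before the alkene is moved because only in the ring is the Z enol ether the sole possible geometry; in an open chain the base would be expected to place the aryloxy group trans to the CH2O arm.
- The two alkylations are separated because the phenol reacts under K2CO3 in the presence of the ketone, whereas the alkoxide needs NaH and therefore the ketal.

## Roads not taken

**Alternative 1:** ring A and ring B are assembled together by cutting C3a–C7a, C4–C5 and C6–C7. Forward, Cp*RuCl(cod) would join the diyne A1 and the alkyne A2 to the fully silylated benzofuran A3.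
- Merits: it is convergent, the side-chain stereocenter comes from a commercial alkynol, C2/C3 arrive trans, and the allylic oxygen is already in place, so neither an inversion nor a SeO2 oxidation is needed.
- Weak points: A1 holds a sensitive silyl-capped ynol ether on a hindered secondary carbon next to an anti diol that needs its own asymmetric synthesis; the regiochemistry of alkyne insertion must be right; the C7 silyl group must be removed; three silyl ethers must be handled at the end.
- Comparison: this road is better in convergence and in avoiding late oxidation-state changes. The chosen plan sets against it a precursor made in four ordinary steps from two commodity chemicals and a single protecting group.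

**Alternative 2:** C2–C3 and O1–C2 are cut. Forward, an allylic ylide from a chiral bicyclic sulfide (isothiocineole type) would add to the silylated salicylaldehyde A4, close to the trans vinyl epoxide, and after fluoride release of the phenoxide give the trans alcohol A5.
- Merits: asymmetric ylide epoxidation of aromatic aldehydes is established, the trans ring is obtained directly, and the oxygenated allyl unit and the side-chain stereocenter are carried in.
- Weak points: a stoichiometric chiral sulfonium salt with a functionalised 2-substituted allyl group must be prepared; the phenoxide has to open the epoxide in the endo sense; two silyl ethers and a free hydroxyl must be told apart before the two acylations.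
- Comparison: in precedent and in sparing the Mitsunobu and SeO2 steps this road is at least as good as the chosen one, and its stepwise form is kept as the fallback for step 5. The chosen plan offers in return a relative configuration fixed by ring geometry and not by ylide selectivity, a recoverable commercial-type ligand, no differentiation of hydroxyl groups, and a new transannular rearrangement as the scientific return.

**Alternative 3:** the aryl ether bond C7a–O1 is cut. Forward, Cs2CO3 in DMSO would turn the C2 hydroxyl of the anti diol A6 into an alkoxide that displaces fluoride para to the acetyl group and gives A7.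
- Merits: the acetyl group serves first as activator and later as the side-chain precursor, and the trans ring follows from the anti diol with retention.
- Weak points: a single para acetyl group is a modest activator; the base meets an enolisable ketone and a diol next to a silyl ether that can migrate; the anti diol with its 1,1-disubstituted alkene needs a multistep auxiliary-based synthesis in which the acetyl group must be masked and unmasked.
- Comparison: the endgame would be as long as the chosen one but free of inversion and SeO2. The chosen plan sets against it a far shorter route to the key-step substrate.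

Key step: step 5

Assumption: the sense of induction of the t-BuLi–bis(oxazoline) pair on this cyclic substrate cannot be deduced from the acyclic cases; the (S,S) ligand is written, and its (R,R) antipode is to be used if the opposite sense is found.

## Route

Step 1
Reactants: 1 1-[4-hydroxy-3-(hydroxymethyl)phenyl]ethanone; 2 3-chloro-2-(chloromethyl)prop-1-ene
Product: 3 1-[4-{[2-(chloromethyl)prop-2-en-1-yl]oxy}-3-(hydroxymethyl)phenyl]ethanone
Conditions: K2CO3, 2 (4 equiv), acetone, reflux
Reagents that add atoms: none
Why: Williamson ether synthesis at the phenol only; the acidic para-acyl phenol is deprotonated by K2CO3 while the benzylic alcohol and the ketone are left alone, and the excess of 2 should suppress double substitution.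

Step 2
Reactants: 3 1-[4-{[2-(chloromethyl)prop-2-en-1-yl]oxy}-3-(hydroxymethyl)phenyl]ethanone
Product: 4 [2-{[2-(chloromethyl)prop-2-en-1-yl]oxy}-5-(2-methyl-1,3-dioxolan-2-yl)phenyl]methanol
Conditions: HOCH2CH2OH, PPTS (cat.), benzene, reflux, Dean–Stark
Reagents that add atoms: ethylene glycol, OCCO
Why: Acid-catalysed ketalisation with azeotropic removal of water; the aryl ketone is the only carbonyl group, and the weak acid PPTS should spare the benzylic alcohol and the allylic chloride.

Step 3
Reactants: 4 [2-{[2-(chloromethyl)prop-2-en-1-yl]oxy}-5-(2-methyl-1,3-dioxolan-2-yl)phenyl]methanol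
Product: 5 3-methylidene-8-(2-methyl-1,3-dioxolan-2-yl)-3,4-dihydro-2H,6H-1,5-benzodioxocine
Conditions: NaH, Bu4NI (cat.), THF–DMF, slow addition (5 mM), 0 to 40 °C
Reagents that add atoms: none
Why: Intramolecular Williamson etherification of the benzylic alkoxide; direct and allylic displacement at the symmetric 2-substituted allyl chloride give the same ring, the ketal leaves no enolisable site for NaH, and high dilution with iodide catalysis should favour the eight-membered ring over oligomers.

Step 4
Reactants: 5 3-methylidene-8-(2-methyl-1,3-dioxolan-2-yl)-3,4-dihydro-2H,6H-1,5-benzodioxocine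
Product: 6 (2Z)-3-methyl-8-(2-methyl-1,3-dioxolan-2-yl)-4H,6H-1,5-benzodioxocine
Conditions: KOt-Bu (0.5 equiv), DMSO, rt
Reagents that add atoms: none
Why: Base-mediated allyl-to-propenyl ether isomerisation; the allylic C2–H next to the aryloxy oxygen is kinetically more acidic than C4–H next to the alkyl ether oxygen, so the alkene should move into conjugation with O1, and the ring admits only the Z geometry.

Step 5
Reactants: 6 (2Z)-3-methyl-8-(2-methyl-1,3-dioxolan-2-yl)-4H,6H-1,5-benzodioxocine
Product: 8 (2R,3R)-5-(2-methyl-1,3-dioxolan-2-yl)-2-(prop-1-en-2-yl)-2,3-dihydro-1-benzofuran-3-ol, via benzylic organolithium 7 (not isolated)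
Conditions: t-BuLi (1.5 equiv), 2,2'-(pentane-3,3-diyl)bis[(4S)-4-(propan-2-yl)-4,5-dihydro-1,3-oxazole] (1.5 equiv), hexane–toluene, −78 °C; then H2O
Reagents that add atoms: none
Why: Proposed new method: t-BuLi bound to the bis(oxazoline) removes one of the two enantiotopic hydrogens at C6, the most acidic C–H of 6 because the carbanion is benzylic and next to oxygen, and the lithio species 7 shifts through a five-membered envelope (C6, O5, C4, C3, C2) in which C6–C2 forms, the allylic C4–O5 bond breaks and C3=C4 becomes the terminal methylene. The closest known reaction types are the enantioselective [2,3]-Wittig rearrangement of open-chain benzyl allyl ethers with t-BuLi and chiral bis(oxazolines) and the ring-contracting [2,3]-Wittig shift of thirteen-membered cyclic allylic ethers; neither has been shown transannularly in a medium ring or onto an oxygen-bearing alkene carbon. Ring B closes by transannular 1,5-bonding, formally a 5-exo-trig attack of the carbanion on C2 with the C2=C3 π bond outside the new ring. C3 of the product (old C6) is set by the ligand-controlled choice between the enantiotopic hydrogens, the shift then taking the invertive course at the lithium-bearing carbon that is usual for this rearrangement. C2 is set relative to C3 by the cis fusion of the two five-membered arrays: O5 and C3 are tied together by the single atom C4 and must leave ring B on the same face, so hydroxyl and propen-2-yl emerge cis. The step needs benzylic lithiation to win over lithiation at the vinylic C2–H, at C4 and at the arene positions ortho to oxygen, and the concerted [2,3] shift to win over the [1,2] radical-pair shift; the low temperature, the hydrocarbon solvent, the ring-enforced Z geometry that keeps C2 within reach of C6, and the ketal, which removes the only carbonyl group, are expected to secure this.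

Step 6
Reactants: 8 (2R,3R)-5-(2-methyl-1,3-dioxolan-2-yl)-2-(prop-1-en-2-yl)-2,3-dihydro-1-benzofuran-3-ol; 9 tiglic acid [(2E)-2-methylbut-2-enoic acid]
Product: 10 (2R,3S)-5-(2-methyl-1,3-dioxolan-2-yl)-2-(prop-1-en-2-yl)-2,3-dihydro-1-benzofuran-3-yl (2E)-2-methylbut-2-enoate
Conditions: PPh3, DIAD, toluene, −20 °C to rt
Reagents that add atoms: none
Why: Mitsunobu esterification; the tiglate displaces the oxyphosphonium group at C3 from the rear, turning the cis (3R) alcohol into the trans (3S) ester, and the non-polar solvent and low temperature should hold back ionisation and elimination.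

Step 7
Reactants: 10 (2R,3S)-5-(2-methyl-1,3-dioxolan-2-yl)-2-(prop-1-en-2-yl)-2,3-dihydro-1-benzofuran-3-yl (2E)-2-methylbut-2-enoate
Product: 11 (2R,3S)-5-acetyl-2-(prop-1-en-2-yl)-2,3-dihydro-1-benzofuran-3-yl (2E)-2-methylbut-2-enoate
Conditions: PPTS (cat.), THF–H2O, rt
Reagents that add atoms: water, O
Why: Acid-catalysed ketal hydrolysis; the ketal of a para-alkoxyaryl ketone opens under conditions mild enough to leave the benzylic ester and the propen-2-yl group untouched.

Step 8
Reactants: 11 (2R,3S)-5-acetyl-2-(prop-1-en-2-yl)-2,3-dihydro-1-benzofuran-3-yl (2E)-2-methylbut-2-enoate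
Product: 12 (2R,3S)-5-[(1R)-1-hydroxyethyl]-2-(prop-1-en-2-yl)-2,3-dihydro-1-benzofuran-3-yl (2E)-2-methylbut-2-enoate
Conditions: RuCl[(R,R)-TsDPEN](p-cymene) (1 mol %), HCO2H–Et3N (5:2), EtOAc, rt
Reagents that add atoms: none
Why: Noyori asymmetric transfer hydrogenation; the (R,R) catalyst should give the (R)-1-arylethanol under catalyst control, independent of the distant ring stereocenters, and does not reduce the C=C bonds; any ring enantiomer carried from step 5 becomes a diastereomer here and can be removed.

Step 9
Reactants: 12 (2R,3S)-5-[(1R)-1-hydroxyethyl]-2-(prop-1-en-2-yl)-2,3-dihydro-1-benzofuran-3-yl (2E)-2-methylbut-2-enoate; 9 tiglic acid [(2E)-2-methylbut-2-enoic acid]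
Product: 13 (1R)-1-[(2R,3S)-3-{[(2E)-2-methylbut-2-enoyl]oxy}-2-(prop-1-en-2-yl)-2,3-dihydro-1-benzofuran-5-yl]ethyl (2E)-2-methylbut-2-enoate
Conditions: DCC, DMAP (cat.), CH2Cl2, 0 °C to rt
Reagents that add atoms: none
Why: Steglich esterification; acylation takes place at oxygen, so the (R) carbinol carbon keeps its configuration.

Step 10
Reactants: 13 (1R)-1-[(2R,3S)-3-{[(2E)-2-methylbut-2-enoyl]oxy}-2-(prop-1-en-2-yl)-2,3-dihydro-1-benzofuran-5-yl]ethyl (2E)-2-methylbut-2-enoate
Product: 15 (1R)-1-[(2R,3S)-3-{[(2E)-2-methylbut-2-enoyl]oxy}-2-(3-oxoprop-1-en-2-yl)-2,3-dihydro-1-benzofuran-5-yl]ethyl (2E)-2-methylbut-2-enoate, via allylic alcohol 14 (not isolated)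
Conditions: SeO2 (1.5 equiv), 1,4-dioxane, 70 °C
Reagents that add atoms: selenium dioxide, O=[Se]=O
Why: SeO2 allylic oxidation (ene reaction, then [2,3]-sigmatropic shift) followed by further oxidation of alcohol 14 to the enal; the electron-rich 1,1-disubstituted alkene should react ahead of the electron-poor tiglate alkenes, and the methyl hydrogens ahead of the hindered C2 methine.

## Compound list

1 | 1-[4-hydroxy-3-(hydroxymethyl)phenyl]ethanone | CC(=O)c1ccc(O)c(CO)c1 | starting material
2 | 3-chloro-2-(chloromethyl)prop-1-ene | C=C(CCl)CCl | starting material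
3 | 1-[4-{[2-(chloromethyl)prop-2-en-1-yl]oxy}-3-(hydroxymethyl)phenyl]ethanone | CC(=O)c1ccc(OCC(=C)CCl)c(CO)c1 | intermediate
4 | [2-{[2-(chloromethyl)prop-2-en-1-yl]oxy}-5-(2-methyl-1,3-dioxolan-2-yl)phenyl]methanol | CC1(OCCO1)c1ccc(OCC(=C)CCl)c(CO)c1 | intermediate
5 | 3-methylidene-8-(2-methyl-1,3-dioxolan-2-yl)-3,4-dihydro-2H,6H-1,5-benzodioxocine | C=C1COc2ccc(C3(C)OCCO3)cc2COC1 | intermediate
6 | (2Z)-3-methyl-8-(2-methyl-1,3-dioxolan-2-yl)-4H,6H-1,5-benzodioxocine | C/C1=C/Oc2ccc(C3(C)OCCO3)cc2COC1 | intermediate
7 | (2Z,6R)-6-lithio-3-methyl-8-(2-methyl-1,3-dioxolan-2-yl)-4H,6H-1,5-benzodioxocine, ligand-bound (C6 drawn for an invertive shift) | C/C1=C/Oc2ccc(C3(C)OCCO3)cc2[C@@H]([Li])OC1 | intermediate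
8 | (2R,3R)-5-(2-methyl-1,3-dioxolan-2-yl)-2-(prop-1-en-2-yl)-2,3-dihydro-1-benzofuran-3-ol | CC(=C)[C@H]1Oc2ccc(C3(C)OCCO3)cc2[C@H]1O | intermediate
9 | tiglic acid, (2E)-2-methylbut-2-enoic acid | C/C=C(\C)C(=O)O | starting material
10 | (2R,3S)-5-(2-methyl-1,3-dioxolan-2-yl)-2-(prop-1-en-2-yl)-2,3-dihydro-1-benzofuran-3-yl (2E)-2-methylbut-2-enoate | CC(=C)[C@H]1Oc2ccc(C3(C)OCCO3)cc2[C@@H]1OC(=O)/C(C)=C/C | intermediate
11 | (2R,3S)-5-acetyl-2-(prop-1-en-2-yl)-2,3-dihydro-1-benzofuran-3-yl (2E)-2-methylbut-2-enoate | CC(=C)[C@H]1Oc2ccc(C(C)=O)cc2[C@@H]1OC(=O)/C(C)=C/C | intermediate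
12 | (2R,3S)-5-[(1R)-1-hydroxyethyl]-2-(prop-1-en-2-yl)-2,3-dihydro-1-benzofuran-3-yl (2E)-2-methylbut-2-enoate | CC(=C)[C@H]1Oc2ccc([C@@H](C)O)cc2[C@@H]1OC(=O)/C(C)=C/C | intermediate
13 | (1R)-1-[(2R,3S)-3-{[(2E)-2-methylbut-2-enoyl]oxy}-2-(prop-1-en-2-yl)-2,3-dihydro-1-benzofuran-5-yl]ethyl (2E)-2-methylbut-2-enoate | CC(=C)[C@H]1Oc2ccc([C@@H](C)OC(=O)/C(C)=C/C)cc2[C@@H]1OC(=O)/C(C)=C/C | intermediate
14 | (1R)-1-[(2R,3S)-2-(3-hydroxyprop-1-en-2-yl)-3-{[(2E)-2-methylbut-2-enoyl]oxy}-2,3-dihydro-1-benzofuran-5-yl]ethyl (2E)-2-methylbut-2-enoate | C=C(CO)[C@H]1Oc2ccc([C@@H](C)OC(=O)/C(C)=C/C)cc2[C@@H]1OC(=O)/C(C)=C/C | intermediate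
15 | (1R)-1-[(2R,3S)-3-{[(2E)-2-methylbut-2-enoyl]oxy}-2-(3-oxoprop-1-en-2-yl)-2,3-dihydro-1-benzofuran-5-yl]ethyl (2E)-2-methylbut-2-enoate | C=C(C=O)[C@H]1Oc2ccc([C@@H](C)OC(=O)/C(C)=C/C)cc2[C@@H]1OC(=O)/C(C)=C/C | target

## Step count and least certain steps

Total: 10 steps. Longest linear sequence: 10 steps (fully linear from 1).

**Step 5 (key step).**
- What may go wrong: lithiation at the vinylic C2–H, at C4 or on the arene in place of C6; a [1,2] radical-pair shift that contracts the ring by one atom only; a carbanion that fails to reach the enol ether carbon and decomposes; or poor discrimination between the enantiotopic hydrogens by the ligand. The last can be corrected in part at step 8, where the minor ring enantiomer becomes a diastereomer.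
- Fallback, known chemistry, from 1 back to the route at 11: MnO2 oxidises the benzylic alcohol of 1 to 5-acetyl-2-hydroxybenzaldehyde F1. TBSCl and imidazole give 5-acetyl-2-[(tert-butyldimethylsilyl)oxy]benzaldehyde F2. The ylide from the (2-methylprop-2-en-1-yl)sulfonium salt of the appropriate enantiomer of isothiocineole adds to the aldehyde, which is far more electrophilic than the aryl ketone, and closes to the trans vinyl epoxide 1-{4-[(tert-butyldimethylsilyl)oxy]-3-[(2S,3S)-3-(prop-1-en-2-yl)oxiran-2-yl]phenyl}ethanone F3. Bu4NF frees the phenoxide, which opens the allylic epoxide carbon with inversion to 1-[(2R,3S)-3-hydroxy-2-(prop-1-en-2-yl)-2,3-dihydro-1-benzofuran-5-yl]ethanone F4. Acylation with 9 (DCC, DMAP), with retention, gives 11. This path also bypasses step 6.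

**Step 3.**
- What may go wrong: intermolecular etherification may outrun the slow closure of the eight-membered ring and give oligomers.
- Fallback, from 4 to 5: the ring is closed under zerovalent-palladium catalysis (Pd(PPh3)4, Cs2CO3, THF, high dilution) as a Tsuji–Trost allylic etherification. Ionisation of the allylic C–O bonds is reversible there, so open-chain oligomers can return to the π-allyl stage and drain into the ring. No compound outside the list is made (F0).

**Step 6.**
- What may go wrong: anti elimination of the activated C3 oxygen with the trans C2 hydrogen, driven by aromatisation to the benzofuran, and ionisation at the benzylic carbon with loss of clean inversion.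
- Fallback, from 8 to 10: inversion and tigloylation are separated. A Mitsunobu reaction with the more acidic, less basic 4-nitrobenzoic acid gives (2R,3S)-5-(2-methyl-1,3-dioxolan-2-yl)-2-(prop-1-en-2-yl)-2,3-dihydro-1-benzofuran-3-yl 4-nitrobenzoate F5. Methanolysis (K2CO3, MeOH) gives the trans alcohol (2R,3S)-5-(2-methyl-1,3-dioxolan-2-yl)-2-(prop-1-en-2-yl)-2,3-dihydro-1-benzofuran-3-ol F6. Acylation with 9 (DCC, DMAP), with retention, gives 10.

**Step 10.**
- What may go wrong: competing ene attack at the C2 methine or at the tiglate methyl groups, over-oxidation, and acid-promoted ionisation of the benzylic esters by selenous acid at 70 °C.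
- Fallback, from 13 to 15: an ene-type chlorination (Ca(OCl)2, solid CO2, CH2Cl2–H2O, 0 °C) transposes the alkene into the methyl group and gives (1R)-1-[(2R,3S)-2-(3-chloroprop-1-en-2-yl)-3-{[(2E)-2-methylbut-2-enoyl]oxy}-2,3-dihydro-1-benzofuran-5-yl]ethyl (2E)-2-methylbut-2-enoate F7. A Kornblum-type oxidation with 4-methylmorpholine N-oxide (NaI cat., NaHCO3, MeCN) then gives 15 under neutral conditions.

## Further compounds

F1 | step 5 | 5-acetyl-2-hydroxybenzaldehyde | CC(=O)c1ccc(O)c(C=O)c1
F2 | step 5 | 5-acetyl-2-[(tert-butyldimethylsilyl)oxy]benzaldehyde | CC(=O)c1ccc(O[Si](C)(C)C(C)(C)C)c(C=O)c1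
F3 | step 5 | 1-{4-[(tert-butyldimethylsilyl)oxy]-3-[(2S,3S)-3-(prop-1-en-2-yl)oxiran-2-yl]phenyl}ethanone | CC(=C)[C@@H]1O[C@H]1c1cc(C(C)=O)ccc1O[Si](C)(C)C(C)(C)C
F4 | step 5 | 1-[(2R,3S)-3-hydroxy-2-(prop-1-en-2-yl)-2,3-dihydro-1-benzofuran-5-yl]ethanone | CC(=C)[C@H]1Oc2ccc(C(C)=O)cc2[C@@H]1O
F0 | step 3 | none | none
F5 | step 6 | (2R,3S)-5-(2-methyl-1,3-dioxolan-2-yl)-2-(prop-1-en-2-yl)-2,3-dihydro-1-benzofuran-3-yl 4-nitrobenzoate | CC(=C)[C@H]1Oc2ccc(C3(C)OCCO3)cc2[C@@H]1OC(=O)c1ccc(cc1)[N+](=O)[O-]
F6 | step 6 | (2R,3S)-5-(2-methyl-1,3-dioxolan-2-yl)-2-(prop-1-en-2-yl)-2,3-dihydro-1-benzofuran-3-ol | CC(=C)[C@H]1Oc2ccc(C3(C)OCCO3)cc2[C@@H]1O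
F7 | step 10 | (1R)-1-[(2R,3S)-2-(3-chloroprop-1-en-2-yl)-3-{[(2E)-2-methylbut-2-enoyl]oxy}-2,3-dihydro-1-benzofuran-5-yl]ethyl (2E)-2-methylbut-2-enoate | C=C(CCl)[C@H]1Oc2ccc([C@@H](C)OC(=O)/C(C)=C/C)cc2[C@@H]1OC(=O)/C(C)=C/C
A1 | alternative 1 | (3S,4R)-3-[(tert-butyldimethylsilyl)oxy]-5-{[(tert-butyldimethylsilyl)oxy]methyl}-4-{[(trimethylsilyl)ethynyl]oxy}hex-5-en-1-yne | C=C(CO[Si](C)(C)C(C)(C)C)[C@@H](OC#C[Si](C)(C)C)[C@@H](O[Si](C)(C)C(C)(C)C)C#C
A2 | alternative 1 | tert-butyl{[(2R)-but-3-yn-2-yl]oxy}dimethylsilane | C#C[C@@H](C)O[Si](C)(C)C(C)(C)C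
A3 | alternative 1 | (2R,3S)-3-(tert-butyldimethylsilyloxy)-2-[3-(tert-butyldimethylsilyloxy)prop-1-en-2-yl]-5-[(1R)-1-(tert-butyldimethylsilyloxy)ethyl]-7-(trimethylsilyl)-2,3-dihydro-1-benzofuran | C=C(CO[Si](C)(C)C(C)(C)C)[C@H]1Oc2c([Si](C)(C)C)cc([C@@H](C)O[Si](C)(C)C(C)(C)C)cc2[C@@H]1O[Si](C)(C)C(C)(C)C
A4 | alternative 2 | 2-[(tert-butyldimethylsilyl)oxy]-5-[(1R)-1-(tert-butyldimethylsilyloxy)ethyl]benzaldehyde | O=Cc1cc([C@@H](C)O[Si](C)(C)C(C)(C)C)ccc1O[Si](C)(C)C(C)(C)C
A5 | alternative 2 | (2R,3S)-2-[3-(tert-butyldimethylsilyloxy)prop-1-en-2-yl]-5-[(1R)-1-(tert-butyldimethylsilyloxy)ethyl]-2,3-dihydro-1-benzofuran-3-ol | C=C(CO[Si](C)(C)C(C)(C)C)[C@H]1Oc2ccc([C@@H](C)O[Si](C)(C)C(C)(C)C)cc2[C@@H]1O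
A6 | alternative 3 | 1-{3-[(1S,2R)-3-{[(tert-butyldimethylsilyl)oxy]methyl}-1,2-dihydroxybut-3-en-1-yl]-4-fluorophenyl}ethanone | C=C(CO[Si](C)(C)C(C)(C)C)[C@@H](O)[C@@H](O)c1cc(C(C)=O)ccc1F
A7 | alternative 3 | 1-{(2R,3S)-2-[3-(tert-butyldimethylsilyloxy)prop-1-en-2-yl]-3-hydroxy-2,3-dihydro-1-benzofuran-5-yl}ethanone | C=C(CO[Si](C)(C)C(C)(C)C)[C@H]1Oc2ccc(C(C)=O)cc2[C@@H]1O
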